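The data are calculated with made-up constants; noise was put on by code.

**The balance.** Every coupling partner charged stays in the flask, free or attached, so a flask that stops moving shows what its starting material costs. One partner per starting material is the zero of my scale.

all flasks: starting material 0.25 M

| run | coupling partner | remark | time |
|---|---|---|---|
| winter | 0.20 M | run made earlier |  |
| spring | 0.53 M | run made earlier |  |
| west | 0.300 M |  | 3.0 min |
| south-west | 0.600 M |  | 3.0 min |

- winter (time / s: starting material / %, tetra adduct / %): 12.0: 57.1, 0.1; 30.0: 52.4, 0; 60.0: 51.7, 0.6; 90.0: 50.3, 0.3; 120: 51.9, 0
- spring (time / s: starting material / %, tetra adduct / %): 10.0: 29.4, 3.6; 20.0: 20.2, 3.7; 40.0: 15.8, 2.9; 60.0: 11.9, 2.8; 120: 9.0, 1.6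

(standard deviation of a reading: 0.5 percentage points)

- part of the starting material that has reacted at the end, west
- part of the starting material that has reacted at the end, south-west
- what raising the concentration of coupling partner from its lowest to its highest value here does to the part of the starting material that has reacted (changes below 5 percentage points count as none) (it falls / it rises / no change)



**First seconds.** Winter has 57.1% of its starting material left at 12.0 s, and spring has 29.4% at 10.0 s. The opening is quick in both.

**The middle.** Winter slows to 52.4% at 30.0 s and reads 51.9% at 120 s, while spring goes on falling. Spring's tetra adduct reads 3.7% at 20.0 s, then fades to 1.6%.

**The end.** Taking the whole charge as spent, the partner bill, meaning partner spent per starting material reacted, reads 1.66 in winter. At the zero of the scale, winter would have reacted 80.0%, but it reads 48.1%. Spring, on the same assumption, reads 2.33, so the bill climbs with the charge, though spring was still moving at its last reading.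

**My reckoning.** I draw a straight line through these two bills against equivalents of partner. It gives 1.87 for west, hence 64.3% reacted. For south-west it gives 2.47, hence 97.1%.

**The forecast.** It says 66% for west, above my figure, and 97% for south-west, level with mine; the trend is that it rises. Its ground: “the partner runs out because the first product takes up a second equivalent”.

**The flask.** West gives 63.1% and south-west 97.7%, so it rises by 35 percentage points.

    starting material + coupling partner → first product + by-product (k = 0.642 /M/s)
    coupling partner + first product → double product + by-product (k = 1.34 /M/s)
    coupling partner + double product → triple product + by-product (k = 1.19 /M/s)
    starting material + tetra adduct → side product (k = 0.827 /M/s)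
    coupling partner + by-product ⇌ idle adduct, settled at all times (K = 4.00 /M)
    coupling partner + triple product → tetra adduct + by-product (k = 0.219 /M/s)

**West's stop.** The partner charge is the main reason for that rise. West's bill comes to 1.90 against my 1.87. West ends with coupling partner, the limiting reagent, at 0% free beside 37% of its starting material. That shrinking supply is part of the story: with it held up, west reaches 100%. A further flask like south-west, but charged with 0.10 M of starting material, reacts 100% of it, keeps 16.7% of its partner free and holds 0.111 M as idle adduct, so its bill is 3.88.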